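The route rests on opening the cyclooctene ring at two opposite bonds: the tetrasubstituted C=C that it shares with the butenolide, and the CH2-CH(CH3) bond between carbinol carbon and cyclopropane. What remains is a linear keto ester. It is an alpha-acyloxy ketone carrying the anti carbinol/side-chain triad and a primary bromide, esterified with a cis-cyclopropyl phosphonoacetic acid that ends in an (E)-enal. One flask closes both rings: base-induced Horner-Wadsworth-Emmons olefination makes the butenolide, then light triggers a silyl-radical Giese closure of the eight-membered ring. The step exploits the Z-locked butenolide alkene and the cis-cyclopropane, four contiguous ring atoms that fold the chain, and the bisected vinylcyclopropane conformation, which sets the CH(CH3) centre.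

Key step: step 18

Remark: lactone 20 is taken as purchasable in the single (1S,5R) form. The formyl carbon of the enal is a traceless activator that leaves as CO in step 19.

**Fragment 1 (steps 1-10)**

Step 1
Reactants: 1 (4-carboxybutyl)triphenylphosphonium bromide; 2 acetone
Product: 4 6-methylhept-5-enoic acid, via ylide carboxylate 3 (not isolated)
Conditions: NaN(SiMe3)2 (2.1 equiv), THF, 0 °C; 2, 0 °C to rt; aq. HCl
Reagents that add atoms: none
Why: Wittig olefination of acetone by the non-stabilised ylide (the second equivalent of base covers the acid) should give the trisubstituted alkene, for which no alkene geometry arises.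

Step 2
Reactants: 4 6-methylhept-5-enoic acid; 5 (S)-4-benzyl-1,3-oxazolidin-2-one
Product: 7 (S)-4-benzyl-3-(6-methylhept-5-enoyl)-1,3-oxazolidin-2-one, via mixed pivalic anhydride 6 (not isolated)
Conditions: t-BuCOCl, Et3N, THF, -20 °C; LiCl, 5, -20 °C to rt
Reagents that add atoms: none
Why: Mixed-anhydride N-acylation of the oxazolidinone, assisted by LiCl, attacks the less hindered carbonyl of 6 and installs the auxiliary without touching the alkene.

Step 3
Reactants: 7 (S)-4-benzyl-3-(6-methylhept-5-enoyl)-1,3-oxazolidin-2-one; 8 3-(trimethylsilyl)prop-2-ynal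
Product: 10 (4S)-4-benzyl-3-[(2S,3S)-3-hydroxy-2-(4-methylpent-3-en-1-yl)-5-(trimethylsilyl)pent-4-ynoyl]-1,3-oxazolidin-2-one, via Z boron enolate 9 (not isolated)
Conditions: Bu2BOTf, Et3N, CH2Cl2, -78 to 0 °C; 8, -78 to 0 °C; pH 7 buffer, MeOH, H2O2, 0 °C
Reagents that add atoms: none
Why: Evans syn aldol reaction in which the Z enolate reacts through a chair Zimmerman-Traxler transition state on the face away from the benzyl group, which sets the side-chain stereocentre and the propargylic carbinol as the syn (2S,3S) pair.

Step 4
Reactants: 10 aldol adduct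
Product: 11 (2R,3S)-2-(4-methylpent-3-en-1-yl)-5-(trimethylsilyl)pent-4-yne-1,3-diol
Conditions: LiBH4, MeOH (1 equiv), Et2O, 0 °C
Reagents that add atoms: none
Why: Reductive cleavage of the imide turns the acyl carbon into the future CH2OAc carbon and breaks no bond at either stereocentre (the change of descriptor is only a change of priorities).

Step 5
Reactants: 11 diol
Product: 12 (2R,3S)-3-hydroxy-2-(4-methylpent-3-en-1-yl)-5-(trimethylsilyl)pent-4-yn-1-yl acetate
Conditions: AcCl (1.05 equiv), 2,4,6-collidine, CH2Cl2, -78 °C
Reagents that add atoms: acetyl chloride, CC(=O)Cl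
Why: Kinetic acylation at low temperature should take the primary hydroxyl in preference to the hindered secondary propargylic one and puts the acetate of the target in place for good.

Step 6
Reactants: 12 monoacetate
Product: 13 (2R,3S)-3-(methanesulfonyloxy)-2-(4-methylpent-3-en-1-yl)-5-(trimethylsilyl)pent-4-yn-1-yl acetate
Conditions: MsCl, Et3N, CH2Cl2, -78 °C
Reagents that add atoms: methanesulfonyl chloride, CS(=O)(=O)Cl
Why: O-sulfonylation forms only an O-S bond, so the carbinol configuration is retained in the propargylic mesylate, which is used crude.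

Step 7
Reactants: 14 2-bromo-1,1-diethoxyethane
Product: 15 bromoacetaldehyde
Conditions: 2 M aq. HCl, 80 °C; extraction into Et2O, MgSO4, used at once
Reagents that add atoms: water, O
Why: Acid-catalysed acetal hydrolysis releases the labile aldehyde just before use.

Step 8
Reactants: 13 propargylic mesylate; 15 bromoacetaldehyde
Product: 17 (2S,3R,4R)-5-bromo-4-hydroxy-2-(4-methylpent-3-en-1-yl)-3-[(trimethylsilyl)ethynyl]pentyl acetate, via allenylzinc 16 (not isolated)
Conditions: Pd(OAc)2 (5 mol%), PPh3 (5 mol%), Et2Zn (3 equiv), THF, -78 to -20 °C; 15; aq. NH4Cl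
Reagents that add atoms: none
Why: Marshall propargylation in which zerovalent palladium ionises the mesylate anti, exchange with Et2Zn gives allenylzinc 16, and 16 adds to the aldehyde through a cyclic SE2' transition state, so that C-C replaces C-O with net inversion and the new carbinol is set anti to the branched substituent.

Step 9
Reactants: 17 bromohydrin
Product: 18 (2S,3R,4R)-5-bromo-4-[(tert-butyldimethylsilyl)oxy]-2-(4-methylpent-3-en-1-yl)-3-[(trimethylsilyl)ethynyl]pentyl acetate
Conditions: TBSOTf, 2,6-lutidine, CH2Cl2, -78 to 0 °C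
Reagents that add atoms: tert-butyldimethylsilyl triflate, CC(C)(C)[Si](C)(C)OS(=O)(=O)C(F)(F)F
Why: Silylation under non-nucleophilic base masks the hydroxyl so that the bromohydrin cannot close to an epoxide under the basic conditions of step 18.

Step 10
Reactants: 18 silyl ether
Product: 19 (2S,3R,4R)-5-bromo-4-[(tert-butyldimethylsilyl)oxy]-3-ethynyl-2-(4-methylpent-3-en-1-yl)pentyl acetate
Conditions: Bu4NF, AcOH (1:1), THF, 0 °C
Reagents that add atoms: none
Why: Buffered fluoride protodesilylation cleaves the C(sp)-Si bond much faster than the secondary O-TBS group and spares acetate and bromide.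

**Fragment 2 (steps 11-15)**

Step 11
Reactants: 20 (1S,5R)-3-oxabicyclo[3.1.0]hexan-2-one
Product: 21 ethyl (1S,2R)-2-(bromomethyl)cyclopropane-1-carboxylate
Conditions: dry HBr, EtOH, 0 °C to rt
Reagents that add atoms: hydrogen bromide, Br; ethanol, CCO
Why: SN2 opening of the protonated lactone at its CH2-O carbon, followed by Fischer esterification, breaks no bond at the ring stereocentres, so the cis-cyclopropane is carried over intact.

Step 12
Reactants: 21 bromo ester
Product: 22 ethyl (1S,2R)-2-[(diethoxyphosphoryl)methyl]cyclopropane-1-carboxylate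
Conditions: P(OEt)3 (neat), 130 °C
Reagents that add atoms: triethyl phosphite, CCOP(OCC)OCC
Why: Michaelis-Arbuzov reaction of the primary bromide, where the ring ester disfavours cationic cyclopropylcarbinyl rearrangement.

Step 13
Reactants: 22 phosphonate ester
Product: 23 diethyl {[(1R,2S)-2-formylcyclopropyl]methyl}phosphonate
Conditions: i-Bu2AlH (1.05 equiv), CH2Cl2, -78 °C; aq. potassium sodium tartrate
Reagents that add atoms: none
Why: Partial reduction stops at the tetrahedral aluminate at low temperature and gives the cis aldehyde, which is slow to enolise because the alpha carbon is cyclopropyl.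

Step 14
Reactants: 23 cyclopropane aldehyde; 24 (1,3-dioxolan-2-ylmethyl)triphenylphosphonium bromide
Product: 26 diethyl ({(1R,2R)-2-[2-(1,3-dioxolan-2-yl)ethenyl]cyclopropyl}methyl)phosphonate (E/Z mixture), via dioxolanyl ylide 25 (not isolated)
Conditions: 24, KOt-Bu, THF, 0 °C; 23, 0 °C to rt
Reagents that add atoms: none
Why: Wittig two-carbon homologation delivers the enal in base-stable masked form, and the alkene mixture converges to E in step 17.

Step 15
Reactants: 26 vinyl dioxolane phosphonate
Product: 28 2-(diethoxyphosphoryl)-2-{(1R,2R)-2-[2-(1,3-dioxolan-2-yl)ethenyl]cyclopropyl}acetic acid (epimers at C-2), via lithiated phosphonate 27 (not isolated)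
Conditions: LiN(i-Pr)2 (2.1 equiv), THF, -78 °C; CO2 (g); aq. HCl to pH 3, 0 °C
Reagents that add atoms: carbon dioxide, O=C=O
Why: Carboxylation of the phosphonate-stabilised carbanion gives the alpha-phosphono acid, and its new centre needs no control because step 18 turns it into an sp2 carbon.

**Union and endgame (steps 16-20)**

Step 16
Reactants: 19 terminal alkyne; 28 phosphono acid
Product: 29 keto ester, that is 19 with C≡CH replaced by C(=O)CH2-O-acyl where acyl is that of 28 and all stereocentres are unchanged
Conditions: Ph3PAuNTf2 (5 mol%), 8-methylquinoline N-oxide (1.3 equiv), PhCl, rt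
Reagents that add atoms: 8-methylquinoline N-oxide, Cc1cccc2ccc[n+]([O-])c12
Why: Gold-catalysed oxidation of a terminal alkyne by an N-oxide (attack at the internal carbon) and capture of the terminal alpha-oxo carbenoid by the carboxylic acid gives the alpha-acyloxy methyl ketone and joins the fragments in one step.

Step 17
Reactants: 29 keto ester dioxolane
Product: 30 keto ester (E)-enal, that is 29 with the dioxolane replaced by CHO
Conditions: p-TsOH·H2O (10 mol%), acetone/H2O, rt
Reagents that add atoms: water, O
Why: Mild acetal hydrolysis frees the enal, and reversible acid-catalysed addition equilibrates the Z portion to the conjugated E isomer while the secondary TBS ether and the acetate survive.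

Step 18
Reactants: 30 keto ester (E)-enal
Product: 32 tricyclic aldehyde, that is the O-TBS ether of the target with CH2CHO in place of the ring CH3, via butenolide bromo enal 31 (not isolated)
Conditions: K2CO3 (3 equiv), 18-crown-6, (Me3Si)3SiH (1.5 equiv), [Ir(dF(CF3)ppy)2(dtbbpy)]PF6 (2 mol%), MeCN (2 mM), rt, 2 h dark, then 450 nm LEDs
Reagents that add atoms: none
Why: In the dark the carbonate deprotonates the phosphonoacetate and the carbanion closes on the neighbouring ketone (intramolecular Horner-Wadsworth-Emmons olefination, 5-exo-trig addition then loss of diethyl phosphate) to forge the tetrasubstituted butenolide C=C of 31; on irradiation the photocatalyst and (Me3Si)3SiH supply a silyl radical that abstracts bromine, the primary radical adds to the beta carbon of the enal (Giese reaction, 8-exo-trig), and the alpha-formyl radical is reduced and protonated. The closest known reactions are the butenolide synthesis from phosphonoacetates of alpha-hydroxy ketones and the silane-mediated photoredox Giese addition of alkyl bromides, which needs a carbonate base anyway, so one charge of reagents serves both events and the lamp only fixes their order. The second closure becomes feasible through the first, because the Z-locked alkene and the cis-cyclopropane fix four contiguous atoms of the nascent ring and bring the CH2 radical next to the enal. The only new stereocentre, the ring CH that bears CH2CHO, is controlled by the cyclopropane: the enal reacts from its bisected s-trans conformation and the tether can reach only the alkene face on the side of the butenolide-bearing ring carbon, which places the CH2CHO group outward and gives the configuration of the target. The carbanion must take the ketone rather than the aldehyde, which the five-membered closure, the E geometry (no ring through it is possible) and the dilution secure. The nucleophilic radical must take the electron-poor enal rather than the electron-rich side-chain alkene or the butenolide (polarity match, 4-exo and 5-endo modes disfavoured) and must cyclise before hydrogen transfer, which the 2 mM silane concentration favours.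

Step 19
Reactants: 32 tricyclic aldehyde
Product: 33 O-TBS ether of the target
Conditions: RhCl(PPh3)3 (1.1 equiv), toluene, 110 °C
Reagents that add atoms: none
Why: Tsuji-Wilkinson decarbonylation (oxidative addition into the formyl C-H bond, CO extrusion, reductive elimination) converts CH2CHO into CH3 without touching the adjacent stereocentre, the esters or the trisubstituted alkene.

Step 20
Reactants: 33 O-TBS ether of the target
Product: 34 target CNP0267808.2
Conditions: HF·pyridine, pyridine, THF, 0 °C to rt
Reagents that add atoms: none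
Why: Buffered fluoride cleavage of the secondary silyl ether frees the ring carbinol and leaves acetate, butenolide and cyclopropane unchanged.

**Compound list**

1 | (4-carboxybutyl)triphenylphosphonium bromide | [Br-].OC(=O)CCCC[P+](c1ccccc1)(c1ccccc1)c1ccccc1 | starting material
2 | acetone | CC(C)=O | starting material
3 | sodium 5-(triphenylphosphoranylidene)pentanoate | [Na+].[O-]C(=O)CCCC=P(c1ccccc1)(c1ccccc1)c1ccccc1 | intermediate
4 | 6-methylhept-5-enoic acid | CC(C)=CCCCC(=O)O | intermediate
5 | (S)-4-benzyl-1,3-oxazolidin-2-one | O=C1OC[C@H](Cc2ccccc2)N1 | starting material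
6 | 6-methylhept-5-enoic pivalic anhydride | CC(C)=CCCCC(=O)OC(=O)C(C)(C)C | intermediate
7 | (S)-4-benzyl-3-(6-methylhept-5-enoyl)-1,3-oxazolidin-2-one | CC(C)=CCCCC(=O)N1C(=O)OC[C@@H]1Cc1ccccc1 | intermediate
8 | 3-(trimethylsilyl)prop-2-ynal | C[Si](C)(C)C#CC=O | starting material
9 | (Z)-dibutylboron enolate of 7 | CCCCB(CCCC)O/C(N1C(=O)OC[C@@H]1Cc1ccccc1)=C\CCC=C(C)C | intermediate
10 | (4S)-4-benzyl-3-[(2S,3S)-3-hydroxy-2-(4-methylpent-3-en-1-yl)-5-(trimethylsilyl)pent-4-ynoyl]-1,3-oxazolidin-2-one | O=C1OC[C@H](Cc2ccccc2)N1C(=O)[C@@H](CCC=C(C)C)[C@H](O)C#C[Si](C)(C)C | intermediate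
11 | (2R,3S)-2-(4-methylpent-3-en-1-yl)-5-(trimethylsilyl)pent-4-yne-1,3-diol | OC[C@@H](CCC=C(C)C)[C@H](O)C#C[Si](C)(C)C | intermediate
12 | (2R,3S)-3-hydroxy-2-(4-methylpent-3-en-1-yl)-5-(trimethylsilyl)pent-4-yn-1-yl acetate | CC(=O)OC[C@@H](CCC=C(C)C)[C@H](O)C#C[Si](C)(C)C | intermediate
13 | (2R,3S)-3-(methanesulfonyloxy)-2-(4-methylpent-3-en-1-yl)-5-(trimethylsilyl)pent-4-yn-1-yl acetate | CC(=O)OC[C@@H](CCC=C(C)C)[C@H](OS(C)(=O)=O)C#C[Si](C)(C)C | intermediate
14 | 2-bromo-1,1-diethoxyethane | CCOC(CBr)OCC | starting material
15 | bromoacetaldehyde | O=CCBr | intermediate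
16 | ethyl(allenyl)zinc from 13, zinc on the silyl-bearing allene terminus and on the side anti to the departed mesylate | CC[Zn]C([Si](C)(C)C)=[C@]=C([H])[C@@H](COC(C)=O)CCC=C(C)C | intermediate
17 | (2S,3R,4R)-5-bromo-4-hydroxy-2-(4-methylpent-3-en-1-yl)-3-[(trimethylsilyl)ethynyl]pentyl acetate | CC(=O)OC[C@@H](CCC=C(C)C)[C@@H]([C@H](CBr)O)C#C[Si](C)(C)C | intermediate
18 | (2S,3R,4R)-5-bromo-4-[(tert-butyldimethylsilyl)oxy]-2-(4-methylpent-3-en-1-yl)-3-[(trimethylsilyl)ethynyl]pentyl acetate | CC(=O)OC[C@@H](CCC=C(C)C)[C@@H]([C@H](CBr)O[Si](C)(C)C(C)(C)C)C#C[Si](C)(C)C | intermediate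
19 | (2S,3R,4R)-5-bromo-4-[(tert-butyldimethylsilyl)oxy]-3-ethynyl-2-(4-methylpent-3-en-1-yl)pentyl acetate | CC(=O)OC[C@@H](CCC=C(C)C)[C@@H]([C@H](CBr)O[Si](C)(C)C(C)(C)C)C#C | intermediate
20 | (1S,5R)-3-oxabicyclo[3.1.0]hexan-2-one | O=C1OC[C@@H]2C[C@H]12 | starting material
21 | ethyl (1S,2R)-2-(bromomethyl)cyclopropane-1-carboxylate | BrC[C@@H]1C[C@@H]1C(=O)OCC | intermediate
22 | ethyl (1S,2R)-2-[(diethoxyphosphoryl)methyl]cyclopropane-1-carboxylate | CCOP(=O)(OCC)C[C@@H]1C[C@@H]1C(=O)OCC | intermediate
23 | diethyl {[(1R,2S)-2-formylcyclopropyl]methyl}phosphonate | CCOP(=O)(OCC)C[C@@H]1C[C@@H]1C=O | intermediate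
24 | (1,3-dioxolan-2-ylmethyl)triphenylphosphonium bromide | [Br-].C1COC(C[P+](c2ccccc2)(c2ccccc2)c2ccccc2)O1 | starting material
25 | (1,3-dioxolan-2-ylmethylidene)triphenylphosphorane | C1COC(C=P(c2ccccc2)(c2ccccc2)c2ccccc2)O1 | intermediate
26 | diethyl ({(1R,2R)-2-[2-(1,3-dioxolan-2-yl)ethenyl]cyclopropyl}methyl)phosphonate, E/Z mixture | CCOP(=O)(OCC)C[C@@H]1C[C@@H]1C=CC1OCCO1 | intermediate
27 | alpha-lithio derivative of 26 | [Li]C(P(=O)(OCC)OCC)[C@@H]1C[C@@H]1C=CC1OCCO1 | intermediate
28 | 2-(diethoxyphosphoryl)-2-{(1R,2R)-2-[2-(1,3-dioxolan-2-yl)ethenyl]cyclopropyl}acetic acid, epimers at C-2 | OC(=O)C(P(=O)(OCC)OCC)[C@@H]1C[C@@H]1C=CC1OCCO1 | intermediate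
29 | keto ester: 2-oxoalkyl ester of 28 derived from 19 (C≡CH becomes C(=O)CH2O-acyl), stereocentres of 19 and 28 retained | CC(=O)OC[C@@H](CCC=C(C)C)[C@@H]([C@H](CBr)O[Si](C)(C)C(C)(C)C)C(=O)COC(=O)C(P(=O)(OCC)OCC)[C@@H]1C[C@@H]1C=CC1OCCO1 | intermediate
30 | keto ester (E)-enal: 29 with the dioxolane hydrolysed to CHO | CC(=O)OC[C@@H](CCC=C(C)C)[C@@H]([C@H](CBr)O[Si](C)(C)C(C)(C)C)C(=O)COC(=O)C(P(=O)(OCC)OCC)[C@@H]1C[C@@H]1/C=C/C=O | intermediate
31 | butenolide bromo enal: alpha-[(1R,2R)-2-((E)-3-oxoprop-1-enyl)cyclopropyl] beta-substituted 2(5H)-furanone carrying the bromo silyloxy acetoxy side chain of 19 | CC(=O)OC[C@@H](CCC=C(C)C)[C@@H]([C@H](CBr)O[Si](C)(C)C(C)(C)C)C1=C(C(=O)OC1)[C@@H]1C[C@@H]1/C=C/C=O | intermediate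
32 | tricyclic aldehyde: O-TBS ether of the target with CH2CHO in place of the ring CH3, spatial arrangement at all six stereocentres as in the target | CC(=O)OC[C@@H](CCC=C(C)C)[C@@H]1C2=C(C(=O)OC2)[C@@H]2C[C@@H]2[C@@H](CC=O)C[C@@H]1O[Si](C)(C)C(C)(C)C | intermediate
33 | O-TBS ether of the target | CC(=O)OC[C@@H](CCC=C(C)C)[C@@H]1C2=C(C(=O)OC2)[C@@H]2C[C@@H]2[C@@H](C)C[C@@H]1O[Si](C)(C)C(C)(C)C | intermediate
34 | CNP0267808.2 | CC(=O)OC[C@@H](CCC=C(C)C)[C@@H]1C2=C(C(=O)OC2)[C@@H]2C[C@@H]2[C@@H](C)C[C@@H]1O | target

Total step count: 20.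
Longest linear sequence: 14 steps (1-6, 8-10, 16-20).

**Steps most likely to fail**

1. Step 18. Hydrogen transfer to the primary radical (from the silane, or by a 1,5-shift from the side chain) may outrun the eight-membered closure. The carbonate may also slowly expel silanolate from the carbon next to the acidified allylic CH of 31.
   Fallback, setting out from 30: the olefination is run alone (LiCl, i-Pr2NEt, MeCN) and 31 is isolated. The ring closure is then moved from a free-radical chain to a metal template by nickel-catalysed reductive conjugate addition (NiCl2(dme), neocuproine, Mn, Et3SiCl, DMF). Here the enal is held as a silyloxyallylnickel species that captures the alkyl fragment. This should give the triethylsilyl enol ether F1, and mild aqueous acid returns it to the route at 32.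

2. Step 8. Zerovalent palladium or the zinc reagent may attack the C-Br bond of 15. The aldehyde may also self-condense, and the anti selectivity may erode with this small aldehyde.
   Fallback, setting out from 13: the halogen is introduced only after the C-C bond. The same propargylation with 2-[(4-methoxybenzyl)oxy]acetaldehyde should give the PMB-protected anti adduct F2. TBSOTf/2,6-lutidine then gives the silyl PMB bis-ether F3, DDQ (CH2Cl2/H2O) frees the primary alcohol F4, and Appel bromination (CBr4, PPh3) rejoins the route at 18.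

3. Step 16. The gold carbenoid may be intercepted by the side-chain alkene or a neighbouring oxygen instead of the scarce acid, or the phosphonate may deactivate the catalyst.
   Fallback, setting out from 18: the ester bond is made by SN2 instead. NBS/AgNO3 (cat., acetone) converts the silylalkyne into the bromoalkyne F5. Hydration ((XPhos)AuNTf2 cat., H2O, 1,2-dichloroethane) gives the alpha-bromomethyl ketone F6. The caesium salt of 28 (Cs2CO3, DMF) then displaces the far more reactive alpha-keto bromide, which rejoins the route at 29.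

**Further compounds**

F1 | step 18 | triethylsilyl enol ether of 32 (E/Z) | CC(=O)OC[C@@H](CCC=C(C)C)[C@@H]1C2=C(C(=O)OC2)[C@@H]2C[C@@H]2[C@@H](C=CO[Si](CC)(CC)CC)C[C@@H]1O[Si](C)(C)C(C)(C)C
F2 | step 8 | anti adduct of 13 with 2-[(4-methoxybenzyl)oxy]acetaldehyde, that is 17 with OPMB for Br | CC(=O)OC[C@@H](CCC=C(C)C)[C@@H]([C@H](COCc1ccc(OC)cc1)O)C#C[Si](C)(C)C
F3 | step 8 | O-TBS ether of F2 | CC(=O)OC[C@@H](CCC=C(C)C)[C@@H]([C@H](COCc1ccc(OC)cc1)O[Si](C)(C)C(C)(C)C)C#C[Si](C)(C)C
F4 | step 8 | primary alcohol, that is 18 with OH for Br | CC(=O)OC[C@@H](CCC=C(C)C)[C@@H]([C@H](CO)O[Si](C)(C)C(C)(C)C)C#C[Si](C)(C)C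
F5 | step 16 | bromoalkyne, that is 18 with Br for the alkynyl SiMe3 | CC(=O)OC[C@@H](CCC=C(C)C)[C@@H]([C@H](CBr)O[Si](C)(C)C(C)(C)C)C#CBr
F6 | step 16 | alpha-bromomethyl ketone from F5 | CC(=O)OC[C@@H](CCC=C(C)C)[C@@H]([C@H](CBr)O[Si](C)(C)C(C)(C)C)C(=O)CBr
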